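**Plan**

- Benzofuran numbering is used: ring A is the fused benzene, ring B the pendant 4-hydroxy-3-methoxyphenyl ring, ring C the dihydrofuran.
- Enabling feature: C2 is benzylic to ring B and para to the ring B hydroxyl, so O1–C2 can form when the ring A phenol adds to a para-quinone methide of ring B.
- Cuts, in order: both benzoate C–O bonds; the C=C of the C5 side chain (back to a 5-formyl group); O1–C2 (ring C); C2–C3 (benzylation of an arylacetyl enolate); C3–C3a (arylation of an acetate unit by 5-iodovanillin).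
- Forward: ring A gains the acetate unit, ring B is joined by Evans alkylation, the open 2,3-diarylpropanol is unmasked, ring C is closed oxidatively, then the C5 chain is extended and both primary alcohols are acylated.
- Stereochemistry: C3 from the (R)-4-benzyloxazolidinone-directed alkylation, C2 set trans to C3 in the ring closure, the E alkene from a stabilised Wittig ylide.

Key step: step 11

Remark: the target SMILES reads as (2S,3R), trans. The primary alcohol is carried through the ring closure as a pivalate because iBu2AlH later removes it in the operation that reduces the acrylate, so no selective desilylation is needed.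

**Route**

Step 1
Reactants: 1 5-iodovanillin
Product: 2 4-(benzyloxy)-3-iodo-5-methoxybenzaldehyde
Conditions: BnBr, K2CO3, DMF, 60 °C
Reagents that add atoms: benzyl bromide, BrCc1ccccc1
Why: Williamson ether synthesis, in which the phenoxide formed by K2CO3 displaces bromide from benzyl bromide by SN2 while the aldehyde is inert.

Step 2
Reactants: 2 4-(benzyloxy)-3-iodo-5-methoxybenzaldehyde
Product: 3 2-[4-(benzyloxy)-3-iodo-5-methoxyphenyl]-1,3-dioxolane
Conditions: ethylene glycol, p-TsOH·H2O (cat.), toluene, reflux, Dean–Stark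
Reagents that add atoms: ethylene glycol, OCCO
Why: Acid-catalysed acetalisation with azeotropic removal of water masks the aldehyde as a dioxolane that should tolerate the organozinc, enolate and hydride reagents of the following steps.

Step 3
Reactants: 3 2-[4-(benzyloxy)-3-iodo-5-methoxyphenyl]-1,3-dioxolane; 4 ethyl bromoacetate
Product: 6 ethyl 2-[2-(benzyloxy)-5-(1,3-dioxolan-2-yl)-3-methoxyphenyl]acetate, via ethyl bromozincacetate 5 (not isolated)
Conditions: 4, Zn dust, TMSCl (cat.), THF, 40 °C; then 3, Pd2(dba)3 (2 mol%), XPhos (8 mol%), THF, 65 °C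
Reagents that add atoms: none
Why: Negishi-type cross-coupling of a Reformatsky reagent, in which oxidative addition of the aryl iodide to zerovalent palladium carrying the bulky XPhos ligand, transmetalation with the zinc enolate and reductive elimination should give the arylacetate with acetal and benzyl ether as spectators.

Step 4
Reactants: 6 ethyl 2-[2-(benzyloxy)-5-(1,3-dioxolan-2-yl)-3-methoxyphenyl]acetate
Product: 7 2-[2-(benzyloxy)-5-(1,3-dioxolan-2-yl)-3-methoxyphenyl]acetic acid
Conditions: LiOH·H2O, THF/MeOH/H2O, rt; then aq. citric acid to pH 4, 0 °C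
Reagents that add atoms: lithium hydroxide, [Li+].[OH-]
Why: Saponification of an unhindered ethyl ester by hydroxide, followed by a mildly acidic work-up that protonates the carboxylate but should leave the dioxolane intact.

Step 5
Reactants: 7 2-[2-(benzyloxy)-5-(1,3-dioxolan-2-yl)-3-methoxyphenyl]acetic acid; 8 (R)-4-benzyl-1,3-oxazolidin-2-one
Product: 10 (4R)-4-benzyl-3-{[2-(benzyloxy)-5-(1,3-dioxolan-2-yl)-3-methoxyphenyl]acetyl}-1,3-oxazolidin-2-one, via mixed pivalic anhydride 9 (not isolated)
Conditions: PivCl, Et3N, THF, −20 °C; then 8, LiCl, −20 °C → rt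
Reagents that add atoms: none
Why: N-Acylation of the oxazolidinone through a mixed pivalic anhydride, in which LiCl and Et3N make the oxazolidinone nucleophilic and the bulky tert-butyl group steers attack to the arylacetyl carbonyl.

Step 6
Reactants: 11 4-(benzyloxy)-3-methoxybenzyl alcohol
Product: 12 4-(benzyloxy)-3-methoxybenzyl bromide
Conditions: PBr3, CH2Cl2, 0 °C
Reagents that add atoms: phosphorus tribromide, BrP(Br)Br
Why: Conversion of a benzylic alcohol into the bromide through a bromophosphite ester and SN2 displacement by bromide; the electron-rich bromide is used without delay.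

Step 7
Reactants: 10 (4R)-4-benzyl-3-{[2-(benzyloxy)-5-(1,3-dioxolan-2-yl)-3-methoxyphenyl]acetyl}-1,3-oxazolidin-2-one; 12 4-(benzyloxy)-3-methoxybenzyl bromide
Product: 14 (4R)-4-benzyl-3-{(2R)-2-[2-(benzyloxy)-5-(1,3-dioxolan-2-yl)-3-methoxyphenyl]-3-[4-(benzyloxy)-3-methoxyphenyl]propanoyl}-1,3-oxazolidin-2-one, via sodium Z-enolate 13 (not isolated)
Conditions: NaN(SiMe3)2, THF, −78 °C; then 12, −78 → −30 °C; AcOH quench at −78 °C
Reagents that add atoms: none
Why: Evans asymmetric alkylation, in which the chelated sodium Z-enolate is shielded on one face by the 4-benzyl group of the (R)-auxiliary, so the benzylic bromide should add from the opposite face and set the future C3 centre as R.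

Step 8
Reactants: 14 (4R)-4-benzyl-3-{(2R)-2-[2-(benzyloxy)-5-(1,3-dioxolan-2-yl)-3-methoxyphenyl]-3-[4-(benzyloxy)-3-methoxyphenyl]propanoyl}-1,3-oxazolidin-2-one
Product: 15 (2R)-2-[2-(benzyloxy)-5-(1,3-dioxolan-2-yl)-3-methoxyphenyl]-3-[4-(benzyloxy)-3-methoxyphenyl]propan-1-ol
Conditions: LiBH4, H2O (1 equiv), Et2O/THF, 0 °C
Reagents that add atoms: none
Why: Reductive removal of the Evans auxiliary, in which LiBH4 attacks the exocyclic imide carbonyl and should deliver the primary alcohol without touching the stereocentre, the acetal or the benzyl ethers.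

Step 9
Reactants: 15 (2R)-2-[2-(benzyloxy)-5-(1,3-dioxolan-2-yl)-3-methoxyphenyl]-3-[4-(benzyloxy)-3-methoxyphenyl]propan-1-ol
Product: 16 (2R)-2-[2-(benzyloxy)-5-(1,3-dioxolan-2-yl)-3-methoxyphenyl]-3-[4-(benzyloxy)-3-methoxyphenyl]propyl pivalate
Conditions: PivCl, pyridine, DMAP (cat.), CH2Cl2, 0 °C → rt
Reagents that add atoms: pivaloyl chloride, CC(C)(C)C(=O)Cl
Why: DMAP-catalysed acylation of a primary alcohol with an acid chloride gives a pivalate that is inert to hydrogenolysis, dilute acid and DDQ.

Step 10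
Reactants: 16 (2R)-2-[2-(benzyloxy)-5-(1,3-dioxolan-2-yl)-3-methoxyphenyl]-3-[4-(benzyloxy)-3-methoxyphenyl]propyl pivalate
Product: 18 (2R)-2-(5-formyl-2-hydroxy-3-methoxyphenyl)-3-(4-hydroxy-3-methoxyphenyl)propyl pivalate, via bisphenol dioxolane 17 (not isolated)
Conditions: H2 (1 atm), Pd/C (10% Pd on carbon), THF, rt; filter; then 1 M aq. HCl, rt
Reagents that add atoms: water, O
Why: Hydrogenolysis of the two aryl benzyl ethers on palladium is followed by acid-catalysed acetal hydrolysis, which is especially easy once the para-hydroxyl is free, and neither operation touches the ester or the stereocentre.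

Step 11
Reactants: 18 (2R)-2-(5-formyl-2-hydroxy-3-methoxyphenyl)-3-(4-hydroxy-3-methoxyphenyl)propyl pivalate
Product: 20 [(2S,3R)-5-formyl-2-(4-hydroxy-3-methoxyphenyl)-7-methoxy-2,3-dihydro-1-benzofuran-3-yl]methyl pivalate, via para-quinone methide 19 (not isolated)
Conditions: DDQ (1.05 equiv), 1,4-dioxane, rt
Reagents that add atoms: none
Why: DDQ should form a charge-transfer complex with the electron-rich ring B and take a hydride from the CH2 group para to its free hydroxyl, and loss of the phenolic proton then gives para-quinone methide 19. The closest known reaction type is the dehydrogenation of 4-alkylphenols to para-quinone methides with DDQ or Ag2O followed by intramolecular capture by an oxygen nucleophile. The ring A phenol, held ortho to the side chain, adds to the exocyclic methide carbon in a 5-exo-trig oxa-Michael addition that forms O1–C2, closes ring C and restores the aromaticity of ring B. The new C2 centre is controlled by the existing C3 centre, since the aryl group takes the side of the forming ring away from the pivaloyloxymethyl group, and because the addition can revert through 19 the trans isomer should also be the thermodynamic outcome. The step needs site selectivity between two phenols and two benzylic positions, which the substrate secures through the para-formyl group that makes ring A electron-poor and through the fact that only the future C2 is benzylic and para to a free hydroxyl on an electron-rich ring. Further dehydrogenation to the benzofuran is held back by using close to one equivalent of oxidant.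

Step 12
Reactants: 20 [(2S,3R)-5-formyl-2-(4-hydroxy-3-methoxyphenyl)-7-methoxy-2,3-dihydro-1-benzofuran-3-yl]methyl pivalate
Product: 21 [(2S,3R)-2-{4-[(tert-butyldimethylsilyl)oxy]-3-methoxyphenyl}-5-formyl-7-methoxy-2,3-dihydro-1-benzofuran-3-yl]methyl pivalate
Conditions: TBSCl, imidazole, DMF, rt
Reagents that add atoms: tert-butyldimethylsilyl chloride, CC(C)(C)[Si](C)(C)Cl
Why: Imidazole-promoted silylation protects the only free hydroxyl, so that the later esterification can involve the two primary alcohols alone.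

Step 13
Reactants: 21 [(2S,3R)-2-{4-[(tert-butyldimethylsilyl)oxy]-3-methoxyphenyl}-5-formyl-7-methoxy-2,3-dihydro-1-benzofuran-3-yl]methyl pivalate; 22 ethyl (triphenylphosphoranylidene)acetate
Product: 23 ethyl (E)-3-[(2S,3R)-2-{4-[(tert-butyldimethylsilyl)oxy]-3-methoxyphenyl}-7-methoxy-3-(pivaloyloxymethyl)-2,3-dihydro-1-benzofuran-5-yl]acrylate
Conditions: 22 (1.3 equiv), toluene, 80 °C
Reagents that add atoms: none
Why: Wittig olefination with a stabilised ylide, whose reversible oxaphosphetane formation should give the E acrylate under neutral conditions that spare the pivalate, the silyl ether and the C2 and C3 centres.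

Step 14
Reactants: 23 ethyl (E)-3-[(2S,3R)-2-{4-[(tert-butyldimethylsilyl)oxy]-3-methoxyphenyl}-7-methoxy-3-(pivaloyloxymethyl)-2,3-dihydro-1-benzofuran-5-yl]acrylate
Product: 24 (E)-3-[(2S,3R)-2-{4-[(tert-butyldimethylsilyl)oxy]-3-methoxyphenyl}-3-(hydroxymethyl)-7-methoxy-2,3-dihydro-1-benzofuran-5-yl]prop-2-en-1-ol
Conditions: iBu2AlH (6 equiv), CH2Cl2, −78 → 0 °C; aq. potassium sodium tartrate
Reagents that add atoms: none
Why: Hydride reduction with iBu2AlH converts the conjugated ester into the allylic alcohol by 1,2-delivery and in the same operation cleaves the pivalate reductively, while the aryl silyl ether is stable at low temperature.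

Step 15
Reactants: 25 4-hydroxybenzoic acid
Product: 27 4-[(tert-butyldimethylsilyl)oxy]benzoic acid, via bis-silylated acid 26 (not isolated)
Conditions: TBSCl (2.2 equiv), imidazole, DMF, rt; then AcOH/THF/H2O, rt
Reagents that add atoms: tert-butyldimethylsilyl chloride, CC(C)(C)[Si](C)(C)Cl
Why: Exhaustive silylation followed by selective hydrolysis of the far more labile silyl ester in mild aqueous acid should leave the phenol protected and the carboxylic acid free.

Step 16
Reactants: 24 (E)-3-[(2S,3R)-2-{4-[(tert-butyldimethylsilyl)oxy]-3-methoxyphenyl}-3-(hydroxymethyl)-7-methoxy-2,3-dihydro-1-benzofuran-5-yl]prop-2-en-1-ol; 27 4-[(tert-butyldimethylsilyl)oxy]benzoic acid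
Product: 28 tris(tert-butyldimethylsilyl) ether of the target (ring B phenol and both benzoate phenols silylated)
Conditions: 27 (2.4 equiv), EDC·HCl, DMAP, CH2Cl2, 0 °C → rt
Reagents that add atoms: none
Why: Steglich esterification, in which the carbodiimide activates the acid as an O-acylisourea and DMAP relays the acyl group to both primary alcohols, with no free phenol present to compete.

Step 17
Reactants: 28 tris(tert-butyldimethylsilyl) ether of the target
Product: 29 quiquesetinerviusin A
Conditions: TBAF (3.3 equiv), AcOH (3.5 equiv), THF, 0 °C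
Reagents that add atoms: none
Why: Fluoride-induced cleavage of the three aryl silyl ethers, driven by the strong Si–F bond, with acetic acid buffering the phenoxides so that the two benzoate esters should not be attacked.

**Compound list**

1 | 5-iodovanillin (4-hydroxy-3-iodo-5-methoxybenzaldehyde) | COc1cc(C=O)cc(I)c1O | starting material
2 | 4-(benzyloxy)-3-iodo-5-methoxybenzaldehyde | COc1cc(C=O)cc(I)c1OCc1ccccc1 | intermediate
3 | 2-[4-(benzyloxy)-3-iodo-5-methoxyphenyl]-1,3-dioxolane | COc1cc(C2OCCO2)cc(I)c1OCc1ccccc1 | intermediate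
4 | ethyl bromoacetate | CCOC(=O)CBr | starting material
5 | ethyl bromozincacetate (Reformatsky reagent) | CCOC(=O)C[Zn]Br | intermediate
6 | ethyl 2-[2-(benzyloxy)-5-(1,3-dioxolan-2-yl)-3-methoxyphenyl]acetate | CCOC(=O)Cc1cc(C2OCCO2)cc(OC)c1OCc1ccccc1 | intermediate
7 | 2-[2-(benzyloxy)-5-(1,3-dioxolan-2-yl)-3-methoxyphenyl]acetic acid | OC(=O)Cc1cc(C2OCCO2)cc(OC)c1OCc1ccccc1 | intermediate
8 | (R)-4-benzyl-1,3-oxazolidin-2-one | O=C1N[C@H](Cc2ccccc2)CO1 | starting material
9 | 2-[2-(benzyloxy)-5-(1,3-dioxolan-2-yl)-3-methoxyphenyl]acetic pivalic anhydride | CC(C)(C)C(=O)OC(=O)Cc1cc(C2OCCO2)cc(OC)c1OCc1ccccc1 | intermediate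
10 | (4R)-4-benzyl-3-{[2-(benzyloxy)-5-(1,3-dioxolan-2-yl)-3-methoxyphenyl]acetyl}-1,3-oxazolidin-2-one | O=C1OC[C@@H](Cc2ccccc2)N1C(=O)Cc1cc(C2OCCO2)cc(OC)c1OCc1ccccc1 | intermediate
11 | 4-(benzyloxy)-3-methoxybenzyl alcohol | COc1cc(CO)ccc1OCc1ccccc1 | starting material
12 | 4-(benzyloxy)-3-methoxybenzyl bromide | COc1cc(CBr)ccc1OCc1ccccc1 | intermediate
13 | sodium Z-enolate of 10 | [Na+].[O-]/C(=C\c1cc(C2OCCO2)cc(OC)c1OCc1ccccc1)N1C(=O)OC[C@H]1Cc1ccccc1 | intermediate
14 | (4R)-4-benzyl-3-{(2R)-2-[2-(benzyloxy)-5-(1,3-dioxolan-2-yl)-3-methoxyphenyl]-3-[4-(benzyloxy)-3-methoxyphenyl]propanoyl}-1,3-oxazolidin-2-one | O=C1OC[C@@H](Cc2ccccc2)N1C(=O)[C@H](Cc1ccc(OCc2ccccc2)c(OC)c1)c1cc(C2OCCO2)cc(OC)c1OCc1ccccc1 | intermediate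
15 | (2R)-2-[2-(benzyloxy)-5-(1,3-dioxolan-2-yl)-3-methoxyphenyl]-3-[4-(benzyloxy)-3-methoxyphenyl]propan-1-ol | OC[C@H](Cc1ccc(OCc2ccccc2)c(OC)c1)c1cc(C2OCCO2)cc(OC)c1OCc1ccccc1 | intermediate
16 | (2R)-2-[2-(benzyloxy)-5-(1,3-dioxolan-2-yl)-3-methoxyphenyl]-3-[4-(benzyloxy)-3-methoxyphenyl]propyl pivalate | CC(C)(C)C(=O)OC[C@H](Cc1ccc(OCc2ccccc2)c(OC)c1)c1cc(C2OCCO2)cc(OC)c1OCc1ccccc1 | intermediate
17 | (2R)-2-[5-(1,3-dioxolan-2-yl)-2-hydroxy-3-methoxyphenyl]-3-(4-hydroxy-3-methoxyphenyl)propyl pivalate | CC(C)(C)C(=O)OC[C@H](Cc1ccc(O)c(OC)c1)c1cc(C2OCCO2)cc(OC)c1O | intermediate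
18 | (2R)-2-(5-formyl-2-hydroxy-3-methoxyphenyl)-3-(4-hydroxy-3-methoxyphenyl)propyl pivalate | CC(C)(C)C(=O)OC[C@H](Cc1ccc(O)c(OC)c1)c1cc(C=O)cc(OC)c1O | intermediate
19 | para-quinone methide of 18: (2R)-2-(5-formyl-2-hydroxy-3-methoxyphenyl)-3-(3-methoxy-4-oxocyclohexa-2,5-dien-1-ylidene)propyl pivalate | CC(C)(C)C(=O)OC[C@H](C=C1C=CC(=O)C(OC)=C1)c1cc(C=O)cc(OC)c1O | intermediate
20 | [(2S,3R)-5-formyl-2-(4-hydroxy-3-methoxyphenyl)-7-methoxy-2,3-dihydro-1-benzofuran-3-yl]methyl pivalate (2,3-trans) | COc1cc([C@H]2Oc3c(OC)cc(C=O)cc3[C@@H]2COC(=O)C(C)(C)C)ccc1O | intermediate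
21 | [(2S,3R)-2-{4-[(tert-butyldimethylsilyl)oxy]-3-methoxyphenyl}-5-formyl-7-methoxy-2,3-dihydro-1-benzofuran-3-yl]methyl pivalate | COc1cc([C@H]2Oc3c(OC)cc(C=O)cc3[C@@H]2COC(=O)C(C)(C)C)ccc1O[Si](C)(C)C(C)(C)C | intermediate
22 | ethyl (triphenylphosphoranylidene)acetate | CCOC(=O)C=P(c1ccccc1)(c1ccccc1)c1ccccc1 | starting material
23 | ethyl (E)-3-[(2S,3R)-2-{4-[(tert-butyldimethylsilyl)oxy]-3-methoxyphenyl}-7-methoxy-3-(pivaloyloxymethyl)-2,3-dihydro-1-benzofuran-5-yl]acrylate | COc1cc([C@H]2Oc3c(OC)cc(/C=C/C(=O)OCC)cc3[C@@H]2COC(=O)C(C)(C)C)ccc1O[Si](C)(C)C(C)(C)C | intermediate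
24 | (E)-3-[(2S,3R)-2-{4-[(tert-butyldimethylsilyl)oxy]-3-methoxyphenyl}-3-(hydroxymethyl)-7-methoxy-2,3-dihydro-1-benzofuran-5-yl]prop-2-en-1-ol | COc1cc([C@H]2Oc3c(OC)cc(/C=C/CO)cc3[C@@H]2CO)ccc1O[Si](C)(C)C(C)(C)C | intermediate
25 | 4-hydroxybenzoic acid | O=C(O)c1ccc(O)cc1 | starting material
26 | tert-butyldimethylsilyl 4-[(tert-butyldimethylsilyl)oxy]benzoate | CC(C)(C)[Si](C)(C)OC(=O)c1ccc(O[Si](C)(C)C(C)(C)C)cc1 | intermediate
27 | 4-[(tert-butyldimethylsilyl)oxy]benzoic acid | O=C(O)c1ccc(O[Si](C)(C)C(C)(C)C)cc1 | intermediate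
28 | [(2S,3R)-2-{4-[(tert-butyldimethylsilyl)oxy]-3-methoxyphenyl}-5-[(E)-3-({4-[(tert-butyldimethylsilyl)oxy]benzoyl}oxy)prop-1-enyl]-7-methoxy-2,3-dihydro-1-benzofuran-3-yl]methyl 4-[(tert-butyldimethylsilyl)oxy]benzoate | COc1cc([C@H]2Oc3c(OC)cc(/C=C/COC(=O)c4ccc(O[Si](C)(C)C(C)(C)C)cc4)cc3[C@@H]2COC(=O)c2ccc(O[Si](C)(C)C(C)(C)C)cc2)ccc1O[Si](C)(C)C(C)(C)C | intermediate
29 | quiquesetinerviusin A, [(2S,3R)-2-(4-hydroxy-3-methoxyphenyl)-5-[(E)-3-(4-hydroxybenzoyloxy)prop-1-enyl]-7-methoxy-2,3-dihydro-1-benzofuran-3-yl]methyl 4-hydroxybenzoate | COc1cc([C@H]2Oc3c(OC)cc(/C=C/COC(=O)c4ccc(O)cc4)cc3[C@@H]2COC(=O)c2ccc(O)cc2)ccc1O | target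

**Step count and risks**

Total step count: 17.
Longest linear sequence: 15 steps (steps 1–5, 7–14, 16 and 17, from 5-iodovanillin).

Steps most likely to fail:

Step 11 (oxidative ring closure). Hydride abstraction may continue on the cyclised product, which is again a 4-alkylphenol, and lead on to the benzofuran. The quinone methide may also oligomerise or tautomerise to the stilbene before the phenol adds, and a purely kinetic closure may give some cis isomer. Fallback: oxidation and ring closure are separated. Setting out from 18, DDQ in methanol should trap the quinone methide with solvent and give (2R)-2-(5-formyl-2-hydroxy-3-methoxyphenyl)-3-(4-hydroxy-3-methoxyphenyl)-3-methoxypropyl pivalate F1 as a mixture of epimers at the benzylic carbon. In a second operation without oxidant, BF3·OEt2 in CH2Cl2 at 0 °C ionises this benzylic ether, which is para to the free hydroxyl. The ring A phenol then forms O1–C2 under equilibrating conditions that should converge both epimers on the trans product, and the route is rejoined at 20.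

Step 7 (Evans alkylation). Alkylation at the enolate carbon next to the ortho-benzyloxy group may be slow. The enolate may break down by loss of the oxazolidinone on warming, and the acidic α-aryl centre of the product may epimerise under base, each of which would erode the selectivity. Fallback: catalytic instead of auxiliary control. Setting out from acid 7, Perkin condensation with commercial 4-(benzyloxy)-3-methoxybenzaldehyde (Ac2O, Et3N, 110 °C) should give (E)-2-[2-(benzyloxy)-5-(1,3-dioxolan-2-yl)-3-methoxyphenyl]-3-[4-(benzyloxy)-3-methoxyphenyl]acrylic acid F2. Homogeneous asymmetric hydrogenation with Ru(OAc)2(H8-BINAP) in methanol under hydrogen pressure, using the ligand antipode that a trial run shows to lead to the R acid, should give (2R)-2-[2-(benzyloxy)-5-(1,3-dioxolan-2-yl)-3-methoxyphenyl]-3-[4-(benzyloxy)-3-methoxyphenyl]propanoic acid F3 without cleaving the benzyl ethers. LiAlH4 in THF at 0 °C then reduces the acid to alcohol 15, where the route is rejoined.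

Step 3 (Negishi-type coupling of the Reformatsky reagent). Oxidative addition or transmetalation at the iodide flanked by the benzyloxy group may be sluggish, so that protodeiodination and self-condensation of the zinc enolate take over. Fallback: the acetate unit is brought in as a malonate. Setting out from 3, copper-catalysed arylation of diethyl malonate (CuI, 2-picolinic acid, Cs2CO3, 1,4-dioxane, 70 °C) should give diethyl 2-[2-(benzyloxy)-5-(1,3-dioxolan-2-yl)-3-methoxyphenyl]malonate F4. Krapcho dealkoxycarbonylation (LiCl, wet DMSO, 150 °C) then removes one ester group and gives 6, where the route is rejoined.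

**Further compounds**

F1 | step 11 | (2R)-2-(5-formyl-2-hydroxy-3-methoxyphenyl)-3-(4-hydroxy-3-methoxyphenyl)-3-methoxypropyl pivalate (both epimers at C3 of the chain) | CC(C)(C)C(=O)OC[C@H](C(OC)c1ccc(O)c(OC)c1)c1cc(C=O)cc(OC)c1O
F2 | step 7 | (E)-2-[2-(benzyloxy)-5-(1,3-dioxolan-2-yl)-3-methoxyphenyl]-3-[4-(benzyloxy)-3-methoxyphenyl]acrylic acid | OC(=O)/C(=C/c1ccc(OCc2ccccc2)c(OC)c1)c1cc(C2OCCO2)cc(OC)c1OCc1ccccc1
F3 | step 7 | (2R)-2-[2-(benzyloxy)-5-(1,3-dioxolan-2-yl)-3-methoxyphenyl]-3-[4-(benzyloxy)-3-methoxyphenyl]propanoic acid | OC(=O)[C@H](Cc1ccc(OCc2ccccc2)c(OC)c1)c1cc(C2OCCO2)cc(OC)c1OCc1ccccc1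
F4 | step 3 | diethyl 2-[2-(benzyloxy)-5-(1,3-dioxolan-2-yl)-3-methoxyphenyl]malonate | CCOC(=O)C(C(=O)OCC)c1cc(C2OCCO2)cc(OC)c1OCc1ccccc1
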